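The benzofuran is disconnected at O1–C2. Its O1, aryl-bearing C2, methoxylated C3 and ring A together are a 3-aryl-4-hydroxycoumarin that has lost its lactone carbonyl carbon, so the heterocycle is made by contracting a chroman-2,4-dione. In one operation hydroxide opens the lactone of a 3-chloro-3-aryl dione, the liberated ring A phenoxide displaces chloride to forge O1–C2 and the furanone ring, and carbon dioxide is expelled. The precursor is the racemic 3-chloro derivative of a 6-prenyl-7-MOM-oxy-3-(2-MOM-oxy-4-methoxyphenyl)-4-hydroxycoumarin, assembled from an acetophenone, diethyl carbonate and an aryllead reagent. Enolate O-methylation and MOM removal finish the synthesis.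

Key step: step 8

Remark: the target has no stereocentre; 12 to 15 are racemic and their single stereocentre disappears when C2 becomes sp2 in step 9. The prenyl group is brought in as its commercial pinacol boronate 3, because a prenyl electrophile cannot be joined directly to a bromoarene that carries a ketone.

Step 1
Reactants: 1 1-(5-bromo-2,4-dihydroxyphenyl)ethanone
Product: 2 1-[5-bromo-2-hydroxy-4-(methoxymethoxy)phenyl]ethanone
Conditions: MOMCl (1.1 equiv), K2CO3, acetone, 0 °C → rt
Reagents that add atoms: chloromethyl methyl ether, COCCl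
Why: Williamson-type O-alkylation in which the 2-hydroxyl is tied up in a hydrogen bond to the acetyl carbonyl, so the unchelated and more acidic 4-hydroxyl (ortho to bromine) is the phenoxide that K2CO3 forms and MOMCl captures.

Step 2
Reactants: 2 1-[5-bromo-2-hydroxy-4-(methoxymethoxy)phenyl]ethanone; 3 4,4,5,5-tetramethyl-2-(3-methylbut-2-en-1-yl)-1,3,2-dioxaborolane (prenylboronic acid pinacol ester)
Product: 4 1-[2-hydroxy-4-(methoxymethoxy)-5-(3-methylbut-2-en-1-yl)phenyl]ethanone
Conditions: Pd(OAc)2 (cat.), t-BuXPhos (cat.), K3PO4 (aq.), THF, 40 °C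
Reagents that add atoms: none
Why: Suzuki–Miyaura coupling of an allylboronate, in which a bulky biaryl di-tert-butylphosphine should let the allylpalladium intermediate settle in its primary sigma-form before reductive elimination and so give the linear prenyl arene, under aqueous phosphate conditions that the ketone, the chelated phenol and the MOM ether tolerate.

Step 3
Reactants: 4 1-[2-hydroxy-4-(methoxymethoxy)-5-(3-methylbut-2-en-1-yl)phenyl]ethanone; 5 diethyl carbonate
Product: 6 4-hydroxy-7-(methoxymethoxy)-6-(3-methylbut-2-en-1-yl)-2H-chromen-2-one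
Conditions: NaH (4 equiv), (EtO)2CO (excess), toluene, 100 °C; then cold aq. HCl to pH 3
Reagents that add atoms: none
Why: Claisen condensation of the methyl ketone enolate with diethyl carbonate followed by lactonisation through the ortho phenoxide is the standard route from 2-hydroxyacetophenones to 4-hydroxycoumarins, driven by formation of the stabilised coumarin enolate and harmless to the MOM ether and the prenyl group.

Step 4
Reactants: 7 2-bromo-5-methoxyphenol
Product: 8 1-bromo-4-methoxy-2-(methoxymethoxy)benzene
Conditions: NaH, THF, 0 °C; MOMCl, 0 °C → rt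
Reagents that add atoms: chloromethyl methyl ether, COCCl
Why: Williamson etherification of the sodium phenoxide with the reactive alpha-chloro ether.

Step 5
Reactants: 8 1-bromo-4-methoxy-2-(methoxymethoxy)benzene
Product: 9 [4-methoxy-2-(methoxymethoxy)phenyl]boronic acid
Conditions: n-BuLi, THF, −78 °C; B(Oi-Pr)3, −78 °C → rt; aq. HCl to pH 5, 0 °C
Reagents that add atoms: triisopropyl borate, CC(C)OB(OC(C)C)OC(C)C; water, O
Why: Bromine–lithium exchange at −78 °C outruns any ortho-lithiation, the aryllithium (stabilised by the neighbouring MOM oxygen) is trapped by the borate, and mild hydrolysis frees the boronic acid (lithiation–borylation).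

Step 6
Reactants: 6 4-hydroxy-7-(methoxymethoxy)-6-(3-methylbut-2-en-1-yl)-2H-chromen-2-one; 9 [4-methoxy-2-(methoxymethoxy)phenyl]boronic acid
Product: 11 4-hydroxy-3-[4-methoxy-2-(methoxymethoxy)phenyl]-7-(methoxymethoxy)-6-(3-methylbut-2-en-1-yl)-2H-chromen-2-one, via [4-methoxy-2-(methoxymethoxy)phenyl]lead triacetate 10 (not isolated)
Conditions: 9 (1.3 equiv), Pb(OAc)4 (1.2 equiv), Hg(OAc)2 (cat.), CHCl3, 40 °C; then 6, pyridine, CHCl3, 60 °C
Reagents that add atoms: none
Why: Pinhey-type arylation in which mercury-catalysed boron-to-lead exchange gives the aryllead triacetate, which in chloroform–pyridine transfers its aryl group by ligand coupling to C3 of the 4-hydroxycoumarin (a reaction class established for ortho-alkoxyaryl groups), the boronic acid being kept in slight excess so that no tetravalent lead or free Hg(OAc)2 is left to attack the prenyl alkene.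

Step 7
Reactants: 11 4-hydroxy-3-[4-methoxy-2-(methoxymethoxy)phenyl]-7-(methoxymethoxy)-6-(3-methylbut-2-en-1-yl)-2H-chromen-2-one
Product: 12 racemic 3-chloro-3-[4-methoxy-2-(methoxymethoxy)phenyl]-7-(methoxymethoxy)-6-(3-methylbut-2-en-1-yl)chromane-2,4-dione
Conditions: NCS (1.05 equiv), CH2Cl2, 0 °C → rt, dark
Reagents that add atoms: N-chlorosuccinimide, O=C1CCC(=O)N1Cl
Why: Electrophilic chlorination of a 1,3-dicarbonyl enol, which is far more nucleophilic toward NCS than the trisubstituted alkene or the alkoxyarenes, and since C3 already bears the aryl group only one chlorine can enter, giving the quaternary chloride as a racemate.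

Step 8
Reactants: 12 racemic 3-chloro-3-[4-methoxy-2-(methoxymethoxy)phenyl]-7-(methoxymethoxy)-6-(3-methylbut-2-en-1-yl)chromane-2,4-dione
Product: 15 racemic 2-[4-methoxy-2-(methoxymethoxy)phenyl]-6-(methoxymethoxy)-5-(3-methylbut-2-en-1-yl)-1-benzofuran-3(2H)-one, via ring-opened chloro keto acid 13 (not isolated), via coumaranone-2-carboxylic acid 14 (not isolated)
Conditions: 12 added slowly to NaOH (aq. 1 M, 4 equiv), THF, 0 °C → rt, Ar, degassed; then degassed aq. NaH2PO4
Reagents that add atoms: none
Why: Hydroxide adds to the C2 lactone carbonyl of 12, an aryl ester far more electrophilic than the conjugated aryl ketone at C4, and the tetrahedral intermediate collapses to the ring A phenoxide and the alpha-chloro-beta-keto carboxylate 13. The phenoxide then attacks the chlorine-bearing carbon, activated by the flanking carbonyl groups and the electron-rich aryl group, in a 5-exo-tet closure that forms the O1–C2 bond and the furanone ring of 14. Carbon dioxide leaves 14 readily because the carbanion left behind is the aromatic benzofuran-3-olate; if decarboxylation comes before closure, the same phenoxide displaces a secondary alpha-keto benzylic chloride and the product is identical. The closest known reaction type is the Perkin coumarin-to-benzofuran contraction, in the variant where 3-halochroman-2,4-diones give 2-substituted coumaran-3-ones in aqueous alkali. The new C2 stereocentre is under no control and forms as a racemate, which does not matter because it becomes sp2 in step 9. The step needs lactone opening to win over cleavage at C4 and over transfer of positive chlorine to hydroxide or to the product enolate, which the ester character of C2, the low temperature and the slow addition of 12 to excess base should secure, while argon and degassed solvents protect the oxidisable enolate of 15.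

Step 9
Reactants: 15 racemic 2-[4-methoxy-2-(methoxymethoxy)phenyl]-6-(methoxymethoxy)-5-(3-methylbut-2-en-1-yl)-1-benzofuran-3(2H)-one
Product: 16 3-methoxy-2-[4-methoxy-2-(methoxymethoxy)phenyl]-6-(methoxymethoxy)-5-(3-methylbut-2-en-1-yl)-1-benzofuran
Conditions: Me2SO4, K2CO3, acetone (degassed), 50 °C, Ar
Reagents that add atoms: dimethyl sulfate, COS(=O)(=O)OC
Why: O-Alkylation of an ambident enolate, in which the potassium benzofuran-3-olate is methylated on oxygen by the hard electrophile to give an aromatic furan, whereas C-attack would have to build a quaternary centre flanked by the aryl group and the ring oxygen.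

Step 10
Reactants: 16 3-methoxy-2-[4-methoxy-2-(methoxymethoxy)phenyl]-6-(methoxymethoxy)-5-(3-methylbut-2-en-1-yl)-1-benzofuran
Product: 17 2-(2-hydroxy-4-methoxyphenyl)-3-methoxy-5-(3-methylbut-2-en-1-yl)-1-benzofuran-6-ol
Conditions: HCl (aq. 3 M, cat.), MeOH, 40 °C
Reagents that add atoms: none
Why: Acid-catalysed acetal exchange with methanol cleaves both aryl MOM ethers under conditions mild enough that the prenyl group should not cyclise onto the neighbouring phenol and the aromatic 3-methoxy enol ether should stay intact.

Compound list
1 | 1-(5-bromo-2,4-dihydroxyphenyl)ethanone | CC(=O)c1cc(Br)c(O)cc1O | starting material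
2 | 1-[5-bromo-2-hydroxy-4-(methoxymethoxy)phenyl]ethanone | CC(=O)c1cc(Br)c(OCOC)cc1O | intermediate
3 | 4,4,5,5-tetramethyl-2-(3-methylbut-2-en-1-yl)-1,3,2-dioxaborolane (prenylboronic acid pinacol ester) | CC(C)=CCB1OC(C)(C)C(C)(C)O1 | starting material
4 | 1-[2-hydroxy-4-(methoxymethoxy)-5-(3-methylbut-2-en-1-yl)phenyl]ethanone | CC(=O)c1cc(CC=C(C)C)c(OCOC)cc1O | intermediate
5 | diethyl carbonate | CCOC(=O)OCC | starting material
6 | 4-hydroxy-7-(methoxymethoxy)-6-(3-methylbut-2-en-1-yl)-2H-chromen-2-one | COCOc1cc2OC(=O)C=C(O)c2cc1CC=C(C)C | intermediate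
7 | 2-bromo-5-methoxyphenol | COc1ccc(Br)c(O)c1 | starting material
8 | 1-bromo-4-methoxy-2-(methoxymethoxy)benzene | COCOc1cc(OC)ccc1Br | intermediate
9 | [4-methoxy-2-(methoxymethoxy)phenyl]boronic acid | COCOc1cc(OC)ccc1B(O)O | intermediate
10 | [4-methoxy-2-(methoxymethoxy)phenyl]lead triacetate | COCOc1cc(OC)ccc1[Pb](OC(C)=O)(OC(C)=O)OC(C)=O | intermediate (not isolated)
11 | 4-hydroxy-3-[4-methoxy-2-(methoxymethoxy)phenyl]-7-(methoxymethoxy)-6-(3-methylbut-2-en-1-yl)-2H-chromen-2-one | COCOc1cc2OC(=O)C(c3ccc(OC)cc3OCOC)=C(O)c2cc1CC=C(C)C | intermediate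
12 | racemic 3-chloro-3-[4-methoxy-2-(methoxymethoxy)phenyl]-7-(methoxymethoxy)-6-(3-methylbut-2-en-1-yl)chromane-2,4-dione | COCOc1cc2OC(=O)C(Cl)(c3ccc(OC)cc3OCOC)C(=O)c2cc1CC=C(C)C | intermediate
13 | racemic 2-chloro-3-[2-hydroxy-4-(methoxymethoxy)-5-(3-methylbut-2-en-1-yl)phenyl]-2-[4-methoxy-2-(methoxymethoxy)phenyl]-3-oxopropanoic acid (ring-opened chloro keto acid, present as its dianion) | COCOc1cc(O)c(C(=O)C(Cl)(C(=O)O)c2ccc(OC)cc2OCOC)cc1CC=C(C)C | intermediate (not isolated)
14 | racemic 2-[4-methoxy-2-(methoxymethoxy)phenyl]-6-(methoxymethoxy)-5-(3-methylbut-2-en-1-yl)-3-oxo-2,3-dihydro-1-benzofuran-2-carboxylic acid (present as its carboxylate) | COCOc1cc2OC(C(=O)O)(c3ccc(OC)cc3OCOC)C(=O)c2cc1CC=C(C)C | intermediate (not isolated)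
15 | racemic 2-[4-methoxy-2-(methoxymethoxy)phenyl]-6-(methoxymethoxy)-5-(3-methylbut-2-en-1-yl)-1-benzofuran-3(2H)-one | COCOc1cc2OC(c3ccc(OC)cc3OCOC)C(=O)c2cc1CC=C(C)C | intermediate
16 | 3-methoxy-2-[4-methoxy-2-(methoxymethoxy)phenyl]-6-(methoxymethoxy)-5-(3-methylbut-2-en-1-yl)-1-benzofuran | COCOc1cc2oc(-c3ccc(OC)cc3OCOC)c(OC)c2cc1CC=C(C)C | intermediate
17 | 2-(2-hydroxy-4-methoxyphenyl)-3-methoxy-5-(3-methylbut-2-en-1-yl)-1-benzofuran-6-ol | COc1ccc(-c2oc3cc(O)c(CC=C(C)C)cc3c2OC)c(O)c1 | target

Total step count: 10. Longest linear sequence: 8 steps (steps 1, 2, 3, 6, 7, 8, 9 and 10, from 1); the ring B branch (steps 4 and 5) joins at step 6.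

Steps most likely to fail

Step 8. Hydroxide may attack chlorine instead of the lactone carbonyl, handing positive chlorine on and returning the enolate of 11, or it may add to the C4 ketone and cleave ring A away as a salicylate before the O1–C2 bond can form. The fallback makes that bond without a halogenated lactone. It sets out from 11, which on prolonged heating with KOH in degassed aqueous ethanol should undergo lactone hydrolysis and decarboxylation to the deoxybenzoin 1-[2-hydroxy-4-(methoxymethoxy)-5-(3-methylbut-2-en-1-yl)phenyl]-2-[4-methoxy-2-(methoxymethoxy)phenyl]ethan-1-one F1. Its phenoxide–enolate dianion, made with LiN(SiMe3)2 (2.1 equiv) in THF at −78 °C, is added to NCS (1.0 equiv). This should give the racemic alpha-chloro ketone 2-chloro-1-[2-hydroxy-4-(methoxymethoxy)-5-(3-methylbut-2-en-1-yl)phenyl]-2-[4-methoxy-2-(methoxymethoxy)phenyl]ethan-1-one F2, which is not isolated. On warming to room temperature its neighbouring phenoxide displaces the secondary benzylic chloride (5-exo-tet, the classical coumaran-3-one closure of 2-hydroxyphenyl alpha-halo ketones). The route is rejoined at 15.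

Step 2. Reductive elimination may take place through the tertiary terminus of the allyl fragment and give the reverse-prenyl isomer, or oxidative addition into the electron-rich, phenoxide-bearing bromide may be so slow that the boronate is lost by protodeboronation. The fallback removes the regiochemical question by coupling a symmetrical allyl group and building the prenyl terminus afterwards. It sets out from 2, which with 2-allyl-4,4,5,5-tetramethyl-1,3,2-dioxaborolane (C=CCB1OC(C)(C)C(C)(C)O1), PdCl2(dppf) and CsF in THF at 65 °C should give 1-[2-hydroxy-4-(methoxymethoxy)-5-(prop-2-en-1-yl)phenyl]ethanone F3. Cross-metathesis of F3 with excess 2-methylbut-2-ene (CC=C(C)C) and second-generation Grubbs catalyst in CH2Cl2 at 40 °C exchanges the terminal methylene for an isopropylidene group with loss of propene. The route is rejoined at 4.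

Step 6. Boron-to-lead exchange may stay incomplete while the electron-rich boronic acid protodeboronates, ligand coupling at the hindered C3 may be slow, and lead or mercury acetates may attack the prenyl alkene. The fallback replaces ligand coupling at lead by a palladium-catalysed cross-coupling of an electrophilic coumarin. It sets out from 6, which with PhI(OAc)2 and Na2CO3 in aqueous methanol at room temperature should give the phenyliodonium ylide 7-(methoxymethoxy)-6-(3-methylbut-2-en-1-yl)-2-oxo-3-(phenyliodonio)-2H-chromen-4-olate F4. Suzuki-type coupling of F4 with boronic acid 9 (Pd(OAc)2, P(t-Bu)3, LiOH, DME–water, room temperature), in which zerovalent palladium inserts into the C3–iodine bond and iodobenzene is released, should deliver the 3-aryl-4-hydroxycoumarin. The route is rejoined at 11.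

Further compounds
F1 | step 8 | 1-[2-hydroxy-4-(methoxymethoxy)-5-(3-methylbut-2-en-1-yl)phenyl]-2-[4-methoxy-2-(methoxymethoxy)phenyl]ethan-1-one | COCOc1cc(O)c(C(=O)Cc2ccc(OC)cc2OCOC)cc1CC=C(C)C
F2 | step 8 | racemic 2-chloro-1-[2-hydroxy-4-(methoxymethoxy)-5-(3-methylbut-2-en-1-yl)phenyl]-2-[4-methoxy-2-(methoxymethoxy)phenyl]ethan-1-one | COCOc1cc(O)c(C(=O)C(Cl)c2ccc(OC)cc2OCOC)cc1CC=C(C)C
F3 | step 2 | 1-[2-hydroxy-4-(methoxymethoxy)-5-(prop-2-en-1-yl)phenyl]ethanone | CC(=O)c1cc(CC=C)c(OCOC)cc1O
F4 | step 6 | 7-(methoxymethoxy)-6-(3-methylbut-2-en-1-yl)-2-oxo-3-(phenyliodonio)-2H-chromen-4-olate | COCOc1cc2OC(=O)C([I+]c3ccccc3)=C([O-])c2cc1CC=C(C)C
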